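**Retrosynthetic overview**

1. Chromene numbering is used for the core: O-1, C-2, C-3, C-4 (C=O), C-4a, C-5 (OH), C-6, C-7 (C=O), C-8 (quaternary), C-8a. Ring A is the carbocycle C-4a/C-5/C-6/C-7/C-8/C-8a; ring B is the dihydropyranone O-1/C-2/C-3/C-4/C-4a/C-8a. The (S)-octanoic acid arm on C-6 is cut last: iminium-catalysed Michael addition of the C-6–H of the bicyclic core to (E)-oct-2-enal, then aldehyde to acid.
2. Ring A is cut at C-5–C-6 (Dieckmann condensation of the acetyl CH3 on C-8 onto a C-5 ester) and ring B at C-4a–C-8a. This leads back to one acyclic ester: the quaternary (C-8) β-keto acid esterified on O-1 by a δ-hydroxy-β-keto ester (C-2 to C-5).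
3. Enabling feature: C-8a is at the carboxyl oxidation level (it carries O-1 and is double-bonded to C-4a), and C-4a lies between the carbonyl carbons C-4 and C-5. The C-4a=C-8a–O-1 unit of ring B is therefore the enol ether of a triacylmethane, and C-4a–C-8a is an enolate-to-ester (Claisen) bond, the bond type that closes the acylphloroglucinol ring in polyketide biosynthesis. The O-1–C-2–C-3–C-4 chain is a built-in tether: the ester oxygen hands the C-8a acyl group to C-4a through a six-membered transition state and can then return only to C-8a.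
4. C-8 is set by auxiliary-controlled alkylation of a chiral lithio-enamine. Its cyclobutylmethyl arm comes from C=C cleavage of (−)-verbenone, which keeps both cyclobutane stereocentres. C-2/C-3 come from methyl (R)-3-hydroxybutanoate by Fráter–Seebach alkylation.
5. Ring order: cyclobutane (excised from the pinane skeleton), then ring B (key step), then ring A.

Key step: step 13

Assumption: the target is treated as the 5-hydroxy-4,7-dioxo enol tautomer drawn in its SMILES; commercial (1S)-(−)-verbenone is taken at high enantiomeric purity and tert-butyl L-valinate as the free base liberated from its hydrochloride; the CIP label of the quaternary carbon changes from S (acid and ester series) to R (from the pyranone on) without any change in spatial arrangement.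

Notation: Cbm = [(1R,3S)-2,2-dimethyl-3-(prop-1-en-2-yl)cyclobutyl]methyl.

**Route**

Step 1
Reactants: 1 (1S,5S)-(−)-verbenone
Product: 2 (1S,3R)-3-acetyl-2,2-dimethylcyclobutane-1-carboxylic acid (cis-pinononic acid)
Conditions: RuCl3·xH2O (2 mol %), NaIO4 (4.1 equiv), CCl4/MeCN/H2O, rt
Reagents that add atoms: sodium periodate, [Na+].[O-]I(=O)(=O)=O; water, O
Why: Oxidative cleavage of the enone C=C bond by catalytic RuO4 (from RuCl3 and NaIO4), with loss of the former C-3 as CO2, opens the six-membered ring of the pinane skeleton and leaves the two bridgehead stereocentres as the cis-1,3 substituents of the cyclobutane.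

Step 2
Reactants: 2 (1S,3R)-3-acetyl-2,2-dimethylcyclobutane-1-carboxylic acid
Product: 3 (1S,3S)-2,2-dimethyl-3-(prop-1-en-2-yl)cyclobutane-1-carboxylic acid
Conditions: Ph3PCH3Br (2.5 equiv), KOt-Bu (3.5 equiv), THF, 0 °C → rt; then dilute aq. HCl
Reagents that add atoms: methyltriphenylphosphonium bromide, C[P+](c1ccccc1)(c1ccccc1)c1ccccc1.[Br-]
Why: Wittig methylenation of the methyl ketone of the potassium carboxylate creates no stereocentre, and the cis-1,3 arrangement (the more stable one on a cyclobutane) should survive the basic ylide.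

Step 3
Reactants: 3 (1S,3S)-2,2-dimethyl-3-(prop-1-en-2-yl)cyclobutane-1-carboxylic acid
Product: 4 [(1S,3S)-2,2-dimethyl-3-(prop-1-en-2-yl)cyclobutyl]methanol
Conditions: LiAlH4 (2 equiv), THF, 0 °C → rt
Reagents that add atoms: none
Why: LiAlH4 reduction of the carboxylic acid to the primary alcohol touches neither the 1,1-disubstituted alkene nor the two stereocentres.

Step 4
Reactants: 4 [(1S,3S)-2,2-dimethyl-3-(prop-1-en-2-yl)cyclobutyl]methanol
Product: 5 (1S,3S)-1-(iodomethyl)-2,2-dimethyl-3-(prop-1-en-2-yl)cyclobutane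
Conditions: I2, PPh3, imidazole, CH2Cl2, 0 °C → rt, dark
Reagents that add atoms: iodine, II
Why: Appel-type iodination converts the primary alcohol into the iodide by SN2 at the CH2 group, so no cyclobutylcarbinyl cation and hence no ring expansion can arise.

Step 5
Reactants: 6 2-(trimethylsilyl)ethanol; 7 2,2,6-trimethyl-4H-1,3-dioxin-4-one
Product: 9 2-(trimethylsilyl)ethyl 3-oxobutanoate, via acetylketene 8 (not isolated)
Conditions: xylene, 135 °C, acetone distilled out
Reagents that add atoms: none
Why: Thermal retro-[4+2] fragmentation of the dioxinone releases acetone and acetylketene, which the alcohol traps (acetoacetylation under neutral conditions).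

Step 6
Reactants: 9 2-(trimethylsilyl)ethyl 3-oxobutanoate; 5 (1S,3S)-1-(iodomethyl)-2,2-dimethyl-3-(prop-1-en-2-yl)cyclobutane
Product: 10 2-(trimethylsilyl)ethyl 2-Cbm-3-oxobutanoate (both C-2 epimers)
Conditions: NaH (1.05 equiv), THF/DMF, 0 °C; then 5, 60 °C
Reagents that add atoms: none
Why: SN2 C-alkylation of the sodium enolate of the β-keto ester by the primary iodide (acetoacetic ester alkylation); the new α-centre is epimerisable and becomes sp2 in the next step, so both epimers are carried on.

Step 7
Reactants: 10 2-(trimethylsilyl)ethyl 2-Cbm-3-oxobutanoate; 11 tert-butyl L-valinate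
Product: 12 2-(trimethylsilyl)ethyl (2Z)-3-{[(2S)-1-tert-butoxy-3-methyl-1-oxobutan-2-yl]amino}-2-Cbm-but-2-enoate
Conditions: BF3·OEt2 (cat.), benzene, reflux, Dean–Stark trap
Reagents that add atoms: none
Why: Acid-catalysed condensation of the ketone with the primary amine should give the hydrogen-bonded (Z)-β-enamino ester, which places the valine stereocentre as controller next to the carbon that becomes quaternary.

Step 8
Reactants: 12 the (Z)-β-enamino ester; 13 1-bromo-3-methylbut-2-ene (prenyl bromide)
Product: 15 2-(trimethylsilyl)ethyl (2S)-2-acetyl-2-Cbm-5-methylhex-4-enoate, via valine imine 14 (not isolated)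
Conditions: LiN(i-Pr)2 (1.1 equiv), THF, −78 °C; 13, −78 → −40 °C; then 10% aq. citric acid/Et2O, rt
Reagents that add atoms: water, O
Why: Auxiliary-controlled alkylation of a chiral lithio-enamine: N-deprotonation gives a rigid aza-enolate in which lithium is held by nitrogen and both ester carbonyls, the valine isopropyl group blocks one face, and prenyl bromide is delivered to the α-carbon on the lithium-ligated open face to set the (S)-quaternary centre, after which mild acid hydrolyses the imine and returns the auxiliary (the facial sense assigned here rests on this chelate model and is known for this method to invert in toluene with HMPA, which is the built-in correction if correlation at the acid stage shows the other face).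

Step 9
Reactants: 15 2-(trimethylsilyl)ethyl (2S)-2-acetyl-2-Cbm-5-methylhex-4-enoate
Product: 16 (2S)-2-acetyl-2-Cbm-5-methylhex-4-enoic acid
Conditions: Bu4NF (1.5 equiv), THF, 0 °C; cold dilute aq. HCl work-up; used at once
Reagents that add atoms: none
Why: Fluoride-induced β-elimination of the 2-(trimethylsilyl)ethyl ester frees the acid without acid or hydroxide, so the alkenes, the cyclobutane and the retro-Claisen-prone β-keto ester should survive; the β-keto acid is kept cold to avoid decarboxylation.

Step 10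
Reactants: 17 methyl (R)-3-hydroxybutanoate
Product: 18 methyl (2R,3R)-3-hydroxy-2-methylbutanoate
Conditions: LiN(i-Pr)2 (2.2 equiv), THF, −78 → −20 °C; MeI, DMPU, −78 → 0 °C; AcOH
Reagents that add atoms: iodomethane, CI
Why: Fráter–Seebach alkylation: the dilithio alkoxide-enolate is a six-membered chelate and iodomethane enters anti to the C-3 methyl group, which should give the anti (2R,3R) product, the future trans C-2/C-3 pair of ring B.

Step 11
Reactants: 18 methyl (2R,3R)-3-hydroxy-2-methylbutanoate
Product: 19 methyl (4R,5R)-5-hydroxy-4-methyl-3-oxohexanoate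
Conditions: MeOAc and LiN(i-Pr)2 (3.5 equiv each), THF, −78 °C; then 18, −78 → −45 °C; AcOH
Reagents that add atoms: methyl acetate, COC(C)=O
Why: Crossed Claisen condensation of excess lithium enolate of methyl acetate with the chelation-activated lithium alkoxide of the β-hydroxy ester gives the δ-hydroxy-β-keto ester, which stays in the flask as its enolate so that the adjacent stereocentre (later C-3) is not epimerised.

Step 12
Reactants: 16 (2S)-2-acetyl-2-Cbm-5-methylhex-4-enoic acid; 19 methyl (4R,5R)-5-hydroxy-4-methyl-3-oxohexanoate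
Product: 21 (2R,3R)-6-methoxy-3-methyl-4,6-dioxohexan-2-yl (2S)-2-acetyl-2-Cbm-5-methylhex-4-enoate, via acid chloride 20 (not isolated)
Conditions: 1-chloro-N,N,2-trimethylprop-1-en-1-amine (1.2 equiv), CH2Cl2, 0 °C; then 19, pyridine, DMAP (cat.), 0 °C → rt
Reagents that add atoms: none
Why: The α-chloroenamine converts the acid into its chloride under neutral conditions and the secondary alcohol is then O-acylated with nucleophilic catalysis by DMAP, an ester synthesis suited to α-quaternary acids; pyridine is too weak to enolise C-3, so no β-elimination is expected and both carbinol-side stereocentres are retained.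

Step 13
Reactants: 21 (2R,3R)-6-methoxy-3-methyl-4,6-dioxohexan-2-yl (2S)-2-acetyl-2-Cbm-5-methylhex-4-enoate
Product: 23 methyl (2R,3R)-6-[(2R)-2-acetyl-1-[(1R,3S)-2,2-dimethyl-3-(prop-1-en-2-yl)cyclobutyl]-5-methylhex-4-en-2-yl]-2,3-dimethyl-4-oxo-3,4-dihydro-2H-pyran-5-carboxylate, via hydroxy triketo ester 22 (not isolated)
Conditions: NaH (1.05 equiv), THF, 0 → 45 °C; AcOH (1.1 equiv); then pyridinium p-toluenesulfonate (10 mol %), toluene, 4 Å MS, 50 °C
Reagents that add atoms: none
Why: Proposed new method: one equivalent of NaH converts only the β-keto ester CH2 (C-4a) of 21 into its enolate, whose carbon adds 6-exo-trig to the ester carbonyl C-8a that the O-1–C-2–C-3–C-4 chain holds five atoms away; the cyclic tetrahedral alkoxide opens at C-8a–O-1 and immediate proton transfer from C-4a–H, now flanked by three carbonyl groups, to the alkoxide gives the strongly stabilised enolate of 22, which makes this 1,5 O→C acyl shift downhill. The closest known reaction types are the Baker–Venkataraman rearrangement (the same six-membered O→C acyl transfer, known from aryl esters) and the Lacey–Dieckmann cyclisation (C-acylation of a β-dicarbonyl enolate by an unactivated alkyl ester), so the new element is an alkyl ester serving as the internal acyl donor towards a β-keto ester enolate. After buffering with AcOH, the catalytic pyridinium salt lets the C-2 hydroxyl add back to the C-8a ketone (6-exo-trig hemiketal) and water is lost across C-4a–C-8a, the standard cyclodehydration of δ-hydroxy-β-dicarbonyl compounds to 2,3-dihydro-4H-pyran-4-ones, so that ring B results with C-4a–C-8a as its newly made ring bond. No stereocentre is created: C-2 and C-3 are carried over from 19 (the single equivalent of base sits on C-4a, so C-3 is not enolised and the acyloxy group is not lost by β-elimination) and the quaternary C-8 cannot epimerise. The selectivity needed is that O-1 ends on C-8a and not on C-5, and the substrate secures it: O-1 is bonded to C-8a from the start and, once released, finds C-8a as the only ketone within six-membered reach, because C-5 is an ester that cannot give the enol ether (lactonisation onto it is slow under mild acid) while C-4 and C-7 would need four- and eight-membered rings.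

Step 14
Reactants: 23 the pyranone ester
Product: 24 (2R,3R,8R)-5-hydroxy-2,3-dimethyl-8-(3-methylbut-2-en-1-yl)-8-Cbm-2,3-dihydro-4H-chromene-4,7(8H)-dione
Conditions: LiN(SiMe3)2 (1.1 equiv), THF, −78 → −20 °C; AcOH
Reagents that add atoms: none
Why: Dieckmann (intramolecular Claisen) condensation: kinetic deprotonation of the acetyl CH3 (C-6, the only unhindered enolisable site because C-8 is quaternary) and 6-exo-trig attack on the C-5 ester, held cis to the C-8 arm on the C-4a=C-8a double bond, should expel methoxide and close ring A as its vinylogous acid anion, while one equivalent of base at low temperature leaves C-3 unenolised so that ring B does not open by β-elimination.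

Step 15
Reactants: 24 the bicyclic core; 25 (E)-oct-2-enal
Product: 26 (3S)-3-[(2R,3R,8R)-5-hydroxy-2,3-dimethyl-8-(3-methylbut-2-en-1-yl)-8-Cbm-4,7-dioxo-3,4,7,8-tetrahydro-2H-chromen-6-yl]octanal (expected to rest largely as its cyclic hemiacetals on O-5 or O-7)
Conditions: (R)-2-[diphenyl(trimethylsilyloxy)methyl]pyrrolidine (20 mol %), CH2Cl2, 0 °C → rt
Reagents that add atoms: none
Why: Iminium-catalysed Michael addition of a cyclic 1,3-dicarbonyl C–H (C-6, the only nucleophilic carbon left) to an enal: in the (E)-iminium ion of 25 the diphenyl(silyloxy)methyl group of the (R)-catalyst shields one face, so C-6 adds to the open face of the enal β-carbon and should set the (S)-centre under catalyst control, the existing stereocentres being remote.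

Step 16
Reactants: 26 the (3S)-aldehyde
Product: 27 (3S)-3-[(2R,3R,8R)-5-hydroxy-2,3-dimethyl-8-(3-methylbut-2-en-1-yl)-8-Cbm-4,7-dioxo-3,4,7,8-tetrahydro-2H-chromen-6-yl]octanoic acid (CNP0208815.1)
Conditions: NaClO2, NaH2PO4, 2-methyl-2-butene (excess), t-BuOH/H2O, 0 °C
Reagents that add atoms: sodium chlorite, [Na+].[O-]Cl=O
Why: Pinnick oxidation of the aldehyde (supplied from the hemiacetal equilibrium) to the carboxylic acid, with the hypochlorous acid by-product intercepted by excess 2-methyl-2-butene so that the enol and the two alkenes are spared and no stereocentre is touched.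

**Compound list**

1 | (1S,5S)-(−)-verbenone, (1S,5S)-4,6,6-trimethylbicyclo[3.1.1]hept-3-en-2-one | CC1=CC(=O)[C@H]2C[C@@H]1C2(C)C | starting material
2 | (1S,3R)-3-acetyl-2,2-dimethylcyclobutane-1-carboxylic acid | OC(=O)[C@H]1C[C@@H](C(C)=O)C1(C)C | intermediate
3 | (1S,3S)-2,2-dimethyl-3-(prop-1-en-2-yl)cyclobutane-1-carboxylic acid | OC(=O)[C@H]1C[C@@H](C(C)=C)C1(C)C | intermediate
4 | [(1S,3S)-2,2-dimethyl-3-(prop-1-en-2-yl)cyclobutyl]methanol | OC[C@H]1C[C@@H](C(C)=C)C1(C)C | intermediate
5 | (1S,3S)-1-(iodomethyl)-2,2-dimethyl-3-(prop-1-en-2-yl)cyclobutane | IC[C@H]1C[C@@H](C(C)=C)C1(C)C | intermediate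
6 | 2-(trimethylsilyl)ethanol | C[Si](C)(C)CCO | starting material
7 | 2,2,6-trimethyl-4H-1,3-dioxin-4-one | CC1=CC(=O)OC(C)(C)O1 | starting material
8 | acetylketene (3-oxobut-1-en-1-one), not isolated | CC(=O)C=C=O | intermediate
9 | 2-(trimethylsilyl)ethyl 3-oxobutanoate | CC(=O)CC(=O)OCC[Si](C)(C)C | intermediate
10 | 2-(trimethylsilyl)ethyl 2-{[(1R,3S)-2,2-dimethyl-3-(prop-1-en-2-yl)cyclobutyl]methyl}-3-oxobutanoate (C-2 epimers) | C=C(C)[C@@H]1C[C@H](CC(C(=O)OCC[Si](C)(C)C)C(C)=O)C1(C)C | intermediate
11 | tert-butyl L-valinate | CC(C)[C@H](N)C(=O)OC(C)(C)C | starting material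
12 | 2-(trimethylsilyl)ethyl (2Z)-3-{[(2S)-1-tert-butoxy-3-methyl-1-oxobutan-2-yl]amino}-2-{[(1R,3S)-2,2-dimethyl-3-(prop-1-en-2-yl)cyclobutyl]methyl}but-2-enoate | C=C(C)[C@@H]1C[C@H](C/C(C(=O)OCC[Si](C)(C)C)=C(\C)N[C@@H](C(C)C)C(=O)OC(C)(C)C)C1(C)C | intermediate
13 | 1-bromo-3-methylbut-2-ene | CC(C)=CCBr | starting material
14 | 2-(trimethylsilyl)ethyl (2S)-2-{1-[(2S)-1-tert-butoxy-3-methyl-1-oxobutan-2-yl]iminoethyl}-2-{[(1R,3S)-2,2-dimethyl-3-(prop-1-en-2-yl)cyclobutyl]methyl}-5-methylhex-4-enoate, not isolated | C=C(C)[C@@H]1C[C@H](C[C@@](C(=O)OCC[Si](C)(C)C)(CC=C(C)C)C(C)=N[C@@H](C(C)C)C(=O)OC(C)(C)C)C1(C)C | intermediate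
15 | 2-(trimethylsilyl)ethyl (2S)-2-acetyl-2-{[(1R,3S)-2,2-dimethyl-3-(prop-1-en-2-yl)cyclobutyl]methyl}-5-methylhex-4-enoate | C=C(C)[C@@H]1C[C@H](C[C@@](C(=O)OCC[Si](C)(C)C)(CC=C(C)C)C(C)=O)C1(C)C | intermediate
16 | (2S)-2-acetyl-2-{[(1R,3S)-2,2-dimethyl-3-(prop-1-en-2-yl)cyclobutyl]methyl}-5-methylhex-4-enoic acid | C=C(C)[C@@H]1C[C@H](C[C@@](C(=O)O)(CC=C(C)C)C(C)=O)C1(C)C | intermediate
17 | methyl (R)-3-hydroxybutanoate | C[C@@H](O)CC(=O)OC | starting material
18 | methyl (2R,3R)-3-hydroxy-2-methylbutanoate | C[C@@H](O)[C@@H](C)C(=O)OC | intermediate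
19 | methyl (4R,5R)-5-hydroxy-4-methyl-3-oxohexanoate | C[C@@H](O)[C@@H](C)C(=O)CC(=O)OC | intermediate
20 | (2S)-2-acetyl-2-{[(1R,3S)-2,2-dimethyl-3-(prop-1-en-2-yl)cyclobutyl]methyl}-5-methylhex-4-enoyl chloride, not isolated | C=C(C)[C@@H]1C[C@H](C[C@@](C(=O)Cl)(CC=C(C)C)C(C)=O)C1(C)C | intermediate
21 | (2R,3R)-6-methoxy-3-methyl-4,6-dioxohexan-2-yl (2S)-2-acetyl-2-{[(1R,3S)-2,2-dimethyl-3-(prop-1-en-2-yl)cyclobutyl]methyl}-5-methylhex-4-enoate | C=C(C)[C@@H]1C[C@H](C[C@@](C(=O)O[C@H](C)[C@@H](C)C(=O)CC(=O)OC)(CC=C(C)C)C(C)=O)C1(C)C | intermediate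
22 | methyl (4S)-4-acetyl-4-{[(1R,3S)-2,2-dimethyl-3-(prop-1-en-2-yl)cyclobutyl]methyl}-2-[(2R,3R)-3-hydroxy-2-methylbutanoyl]-7-methyl-3-oxooct-6-enoate (C-2 enolised), not isolated | C=C(C)[C@@H]1C[C@H](C[C@@](C(=O)C(C(=O)OC)C(=O)[C@H](C)[C@@H](C)O)(CC=C(C)C)C(C)=O)C1(C)C | intermediate
23 | methyl (2R,3R)-6-[(2R)-2-acetyl-1-[(1R,3S)-2,2-dimethyl-3-(prop-1-en-2-yl)cyclobutyl]-5-methylhex-4-en-2-yl]-2,3-dimethyl-4-oxo-3,4-dihydro-2H-pyran-5-carboxylate | C=C(C)[C@@H]1C[C@H](C[C@@](C2=C(C(=O)OC)C(=O)[C@H](C)[C@@H](C)O2)(CC=C(C)C)C(C)=O)C1(C)C | intermediate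
24 | (2R,3R,8R)-5-hydroxy-2,3-dimethyl-8-(3-methylbut-2-en-1-yl)-8-{[(1R,3S)-2,2-dimethyl-3-(prop-1-en-2-yl)cyclobutyl]methyl}-2,3-dihydro-4H-chromene-4,7(8H)-dione | C=C(C)[C@@H]1C[C@H](C[C@@]2(CC=C(C)C)C(=O)C=C(O)C3=C2O[C@H](C)[C@@H](C)C3=O)C1(C)C | intermediate
25 | (E)-oct-2-enal | CCCCC/C=C/C=O | starting material
26 | (3S)-3-[(2R,3R,8R)-5-hydroxy-2,3-dimethyl-8-(3-methylbut-2-en-1-yl)-8-{[(1R,3S)-2,2-dimethyl-3-(prop-1-en-2-yl)cyclobutyl]methyl}-4,7-dioxo-3,4,7,8-tetrahydro-2H-chromen-6-yl]octanal (open form of the hemiacetals) | C=C(C)[C@@H]1C[C@H](C[C@@]2(CC=C(C)C)C(=O)C([C@@H](CCCCC)CC=O)=C(O)C3=C2O[C@H](C)[C@@H](C)C3=O)C1(C)C | intermediate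
27 | (3S)-3-[(2R,3R,8R)-5-hydroxy-2,3-dimethyl-8-(3-methylbut-2-en-1-yl)-8-{[(1R,3S)-2,2-dimethyl-3-(prop-1-en-2-yl)cyclobutyl]methyl}-4,7-dioxo-3,4,7,8-tetrahydro-2H-chromen-6-yl]octanoic acid | C=C(C)[C@@H]1C[C@H](C[C@@]2(CC=C(C)C)C(=O)C([C@@H](CCCCC)CC(=O)O)=C(O)C3=C2O[C@H](C)[C@@H](C)C3=O)C1(C)C | target

**Step count and risks**

Total steps: 16. Longest linear sequence: 13 steps (steps 1–4, 6–9 and 12–16); steps 5 and 10–11 are side branches.

Step 13 (Proposed new method). What may go wrong:
- the stabilised enolate may fail to add to the hindered, α-quaternary ester carbonyl;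
- the tetrahedral intermediate may collapse by retro-Claisen loss of the quaternary carbon instead of the alkoxide;
- on the acid stage, lactonisation onto the C-5 ester may compete with closure onto C-8a.

Fallback by known chemistry, setting out from 19 (with acid chloride 20, made from 16 as in step 12) and rejoining the route at 23. The hydroxyl of 19 is silylated (Et3SiCl, imidazole, CH2Cl2) to give methyl (4R,5R)-4-methyl-3-oxo-5-(triethylsilyloxy)hexanoate F1. Its magnesium enolate (MgCl2, Et3N, MeCN, 0 °C) is C-acylated intermolecularly by 20, the standard magnesium-mediated C-acylation of β-keto esters, to give methyl (4S)-4-acetyl-4-Cbm-7-methyl-2-[(2R,3R)-2-methyl-3-(triethylsilyloxy)butanoyl]-3-oxooct-6-enoate F2. Pyridinium p-toluenesulfonate in MeOH, then warming in toluene, removes the silyl group and closes the freed hydroxyl onto C-8a with loss of water to give 23. This detour also avoids ester 21.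

Step 8. What may go wrong: insufficient facial discrimination in the alkylation of the chelated aza-enolate when the α-substituent is a bulky β-branched CH2 group, or incomplete enamine formation in step 7 feeding it.

Fallback setting out from 5 and rejoining at 16: catalytic phase-transfer asymmetric alkylation in place of the stoichiometric auxiliary. The sodium enolate of tert-butyl acetoacetate (NaH, THF/DMF, 60 °C) is alkylated with 5 to give tert-butyl 2-Cbm-3-oxobutanoate F3. Prenylation with 13 under a chiral C2-symmetric N-spiro bis(binaphthyl)ammonium bromide bearing 3,4,5-trifluorophenyl groups (1 mol %, 50% aq. KOH, toluene, −40 °C; catalyst enantiomer chosen by correlation) should give tert-butyl (2S)-2-acetyl-2-Cbm-5-methylhex-4-enoate F4. Me3SiOTf with 2,6-lutidine (CH2Cl2, 0 °C), then aqueous work-up, cleaves the tert-butyl ester without protic acid to give 16.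

Step 16. What may go wrong: electrophilic chlorination of the enolised trione or of the trisubstituted alkene by hypochlorous acid, or a hemiacetal–aldehyde equilibrium that keeps the aldehyde unavailable.

Fallback setting out from 26 and rejoining at 27: TEMPO (10 mol %) with PhI(OAc)2 in CH2Cl2 at rt oxidises the hemiacetal form of 26 to the enol δ-lactone F5 (the (4S)-4-pentyl-3,4-dihydro-2H-pyran-2-one ring fused through O-5 and C-6 of the core). LiOH in THF/H2O at 0 °C, then mild acidification, opens the lactone to 27.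

Further compounds
F1 | step 13 | methyl (4R,5R)-4-methyl-3-oxo-5-(triethylsilyloxy)hexanoate | CC[Si](CC)(CC)O[C@H](C)[C@@H](C)C(=O)CC(=O)OC
F2 | step 13 | methyl (4S)-4-acetyl-4-{[(1R,3S)-2,2-dimethyl-3-(prop-1-en-2-yl)cyclobutyl]methyl}-7-methyl-2-[(2R,3R)-2-methyl-3-(triethylsilyloxy)butanoyl]-3-oxooct-6-enoate | C=C(C)[C@@H]1C[C@H](C[C@@](C(=O)C(C(=O)OC)C(=O)[C@H](C)[C@@H](C)O[Si](CC)(CC)CC)(CC=C(C)C)C(C)=O)C1(C)C
F3 | step 8 | tert-butyl 2-{[(1R,3S)-2,2-dimethyl-3-(prop-1-en-2-yl)cyclobutyl]methyl}-3-oxobutanoate | C=C(C)[C@@H]1C[C@H](CC(C(=O)OC(C)(C)C)C(C)=O)C1(C)C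
F4 | step 8 | tert-butyl (2S)-2-acetyl-2-{[(1R,3S)-2,2-dimethyl-3-(prop-1-en-2-yl)cyclobutyl]methyl}-5-methylhex-4-enoate | C=C(C)[C@@H]1C[C@H](C[C@@](C(=O)OC(C)(C)C)(CC=C(C)C)C(C)=O)C1(C)C
F5 | step 16 | enol δ-lactone of 27 closed on O-5, with the (S)-pentyl-bearing carbon attached to C-6 | C=C(C)[C@@H]1C[C@H](C[C@@]2(CC=C(C)C)C(=O)C3=C(OC(=O)C[C@@H]3CCCCC)C4=C2O[C@H](C)[C@@H](C)C4=O)C1(C)C
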